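**Retrosynthetic overview**
1. The target is a 2-(furan-2-yl)-1,4-benzoquinone carrying an (S)-configured prenyl/senecioate side chain at furan C4. Quinone numbering used here: C1(=O) next to the furyl-bearing C2, then C3–H, C4(=O), C5–H, C6–H.
2. Key disconnection: the quinone bond C4–C5, formed in the last step by 6π electrocyclisation of a (Z)-dienylketene released thermally (4π opening) from a 4-ethenyl-4-hydroxy-3-furylcyclobut-2-enone, followed by hydroquinone-to-quinone oxidation.
3. Enabling feature: the para-dioxygenated six-membered carbocycle. Its C4(=O)–C3H=C2(furyl)–C1(–O) unit is a cyclobutenone carbinol in ring-expanded form and C5=C6 is the vinyl group on that carbinol, so the hydroquinone-level ring is a valence isomer of a strained four-membered carbinol.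
4. Cyclobutenone ⇐ C5-magnesiated furan with the finished side chain + 3-isopropoxy-4-silyloxy-4-vinylcyclobutenone (from diisopropyl squarate), joined with carbonyl transposition. Side chain ⇐ asymmetric allylation of 5-bromofuran-3-carbaldehyde, cross-metathesis, esterification.
5. Ring order: the furan and the four-membered ring are bought; the quinone ring is the only ring made, and it is made in the final step.

Key step: step 8

Remark: 5-bromofuran-3-carbaldehyde, diisopropyl squarate, 3-methylbut-2-enoic acid and (−)-Ipc2B(allyl) (pentane solution) are taken as purchasable; the cyclobutene carbinol centre in 4, 5, 12 and 13 is uncontrolled, which is of no consequence because it becomes sp2 in step 8.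

**Step 1**
Reactants: 1 diisopropyl squarate (3,4-diisopropoxycyclobut-3-ene-1,2-dione)
Product: 3 3-isopropoxycyclobut-3-ene-1,2-dione, via hydride adduct 2 (not isolated)
Conditions: LiAlH(OtBu)3, THF, −78 → −20 °C; then 6 M HCl, CH2Cl2, 0 °C → rt
Reagents that add atoms: water, O
Why: 1,2-reduction of one squarate carbonyl followed by acid-induced ionisation of the carbinol to an isopropoxy-stabilised cyclobutenyl cation and hydrolysis with loss of isopropanol (Stork–Danheiser-type carbonyl transposition) should give the semisquarate ester; the racemic carbinol centre of 2 is destroyed.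

**Step 2**
Reactants: 3 3-isopropoxycyclobut-3-ene-1,2-dione
Product: 4 4-ethenyl-4-hydroxy-3-isopropoxycyclobut-2-en-1-one (racemic)
Conditions: CH2=CHMgBr, THF, −78 °C; aq NH4Cl
Reagents that add atoms: vinylmagnesium bromide, C=C[Mg]Br
Why: Grignard 1,2-addition should occur at the ketone-like carbonyl next to the isopropoxy-bearing carbon, because the other carbonyl is a deactivated vinylogous ester, as in additions to 3-alkoxycyclobutenediones; the new carbinol centre forms as a racemate and is erased in step 8.

**Step 3**
Reactants: 4 4-ethenyl-4-hydroxy-3-isopropoxycyclobut-2-en-1-one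
Product: 5 4-ethenyl-3-isopropoxy-4-(trimethylsilyloxy)cyclobut-2-en-1-one (racemic)
Conditions: Me3SiCl, imidazole, DMF, 0 °C → rt
Reagents that add atoms: chlorotrimethylsilane, C[Si](C)(C)Cl
Why: O-silylation of the tertiary alcohol masks the acidic proton so that one equivalent of the valuable organometallic suffices in step 7, and the trimethylsilyl ether is removed again by the acid of that step.

**Step 4**
Reactants: 6 5-bromofuran-3-carbaldehyde
Product: 7 (1S)-1-(5-bromofuran-3-yl)but-3-en-1-ol
Conditions: (−)-Ipc2B(allyl), Et2O, −78 °C; then NaOH, H2O2, 0 °C → rt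
Reagents that add atoms: (−)-B-allyldiisopinocampheylborane, C=CCB([C@@H]1C[C@@H]2C[C@H]([C@H]1C)C2(C)C)[C@@H]1C[C@@H]2C[C@H]([C@H]1C)C2(C)C
Why: Brown asymmetric allylboration through a chair Zimmerman–Traxler transition state; the (−)-Ipc2B reagent is expected to attack the Si face of the heteroaryl aldehyde, as it does with benzaldehyde, which sets the (S)-carbinol.

**Step 5**
Reactants: 7 (1S)-1-(5-bromofuran-3-yl)but-3-en-1-ol
Product: 8 (1S)-1-(5-bromofuran-3-yl)-4-methylpent-3-en-1-ol
Conditions: 2-methyl-2-butene (excess), second-generation Grubbs catalyst (H2IMes)(PCy3)Cl2Ru=CHPh (5 mol %), CH2Cl2, 40 °C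
Reagents that add atoms: 2-methyl-2-butene, CC=C(C)C
Why: Olefin cross-metathesis with excess 2-methyl-2-butene should exchange the terminal methylene for an isopropylidene group with loss of propene, giving the prenyl terminus without touching the carbinol centre or the aryl bromide.

**Step 6**
Reactants: 8 (1S)-1-(5-bromofuran-3-yl)-4-methylpent-3-en-1-ol; 9 3-methylbut-2-enoic acid (senecioic acid)
Product: 10 (1S)-1-(5-bromofuran-3-yl)-4-methylpent-3-en-1-yl 3-methylbut-2-enoate
Conditions: DCC, DMAP (cat.), CH2Cl2, 0 °C → rt
Reagents that add atoms: none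
Why: Steglich esterification acylates the secondary alcohol at oxygen with retention of configuration and avoids the acid chloride/amine conditions that deconjugate senecioates through a vinylketene.

**Step 7**
Reactants: 10 (1S)-1-(5-bromofuran-3-yl)-4-methylpent-3-en-1-yl 3-methylbut-2-enoate; 5 4-ethenyl-3-isopropoxy-4-(trimethylsilyloxy)cyclobut-2-en-1-one
Product: 13 (1S)-1-[5-(4-ethenyl-4-hydroxy-3-oxocyclobut-1-en-1-yl)furan-3-yl]-4-methylpent-3-en-1-yl 3-methylbut-2-enoate (two carbinol epimers), via furylmagnesium chloride 11 (not isolated), via tertiary carbinol 12 (not isolated)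
Conditions: i-PrMgCl·LiCl, THF, −15 → 0 °C; then 5, −40 → 0 °C; then 1 M HCl, THF, 0 °C → rt
Reagents that add atoms: water, O
Why: Bromine–magnesium exchange at the furan α-position with i-PrMgCl·LiCl should be fast enough at or below 0 °C to spare the hindered, conjugated ester; the furyl Grignard then adds to the strained cyclobutenone carbonyl of 5, and on acidification the furyl carbinol ionises to an isopropoxy-stabilised cation that is hydrolysed with loss of isopropanol (Stork–Danheiser carbonyl transposition) while the silyl ether is cleaved, which puts the furyl group at C3 next to the vinyl carbinol at C4 without regiochemical ambiguity (conjugate addition–elimination at the isopropoxy carbon would give the same constitution), and the uncontrolled carbinol centre is erased in step 8.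

**Step 8**
Reactants: 13 (1S)-1-[5-(4-ethenyl-4-hydroxy-3-oxocyclobut-1-en-1-yl)furan-3-yl]-4-methylpent-3-en-1-yl 3-methylbut-2-enoate
Product: 16 (1S)-1-[5-(3,6-dioxocyclohexa-1,4-dien-1-yl)furan-3-yl]-4-methylpent-3-en-1-yl 3-methylbut-2-enoate (target), via dienylketene 14 (not isolated), via hydroquinone 15 (not isolated)
Conditions: PhMe (degassed, dilute), 110 °C; then Ag2O, MgSO4, Et2O, rt
Reagents that add atoms: none
Why: Heating should open the cyclobutenone by conrotatory 4π electrocyclic cleavage of the bond between the carbonyl carbon and the carbinol carbon, the C4 hydroxyl rotating outward (donor torquoselectivity) so that the vinyl group turns inward and (Z)-dienylketene 14 results. Thermal disrotatory 6π electrocyclisation then joins the ketene carbon to the terminal vinyl carbon (quinone bond C4–C5), closing the six-membered ring, and tautomerisation of the cyclohexadienone gives hydroquinone 15, which Ag2O dehydrogenates to quinone 16. The closest known reaction type is the Moore rearrangement, the thermal ring expansion of 4-alkenyl-4-hydroxycyclobutenones to hydroquinones and quinones. No stereocentre is created: the carbinol carbon becomes the sp2 carbon C1, so both epimers of 13 converge on one product, and the remote (S)-centre is not involved. The step needs inward rotation of the vinyl group and closure at carbon instead of trapping of the ketene by the hydroxyl (butenolide formation); the 4-hydroxy donor and the fast, aromatisation-driven intramolecular closure should secure this, and the neutral, base-free conditions should spare the ester, the prenyl alkene and the furan.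

**Compound list**
1 | diisopropyl squarate (3,4-diisopropoxycyclobut-3-ene-1,2-dione) | CC(C)OC1=C(OC(C)C)C(=O)C1=O | starting material
2 | 4-hydroxy-2,3-diisopropoxycyclobut-2-en-1-one (racemic) | CC(C)OC1=C(OC(C)C)C(=O)C1O | intermediate
3 | 3-isopropoxycyclobut-3-ene-1,2-dione | CC(C)OC1=CC(=O)C1=O | intermediate
4 | 4-ethenyl-4-hydroxy-3-isopropoxycyclobut-2-en-1-one (racemic) | C=CC1(O)C(OC(C)C)=CC1=O | intermediate
5 | 4-ethenyl-3-isopropoxy-4-(trimethylsilyloxy)cyclobut-2-en-1-one (racemic) | C=CC1(O[Si](C)(C)C)C(OC(C)C)=CC1=O | intermediate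
6 | 5-bromofuran-3-carbaldehyde | O=Cc1coc(Br)c1 | starting material
7 | (1S)-1-(5-bromofuran-3-yl)but-3-en-1-ol | C=CC[C@H](O)c1coc(Br)c1 | intermediate
8 | (1S)-1-(5-bromofuran-3-yl)-4-methylpent-3-en-1-ol | CC(C)=CC[C@H](O)c1coc(Br)c1 | intermediate
9 | 3-methylbut-2-enoic acid (senecioic acid) | CC(C)=CC(=O)O | starting material
10 | (1S)-1-(5-bromofuran-3-yl)-4-methylpent-3-en-1-yl 3-methylbut-2-enoate | CC(C)=CC[C@H](OC(=O)C=C(C)C)c1coc(Br)c1 | intermediate
11 | [4-[(1S)-4-methyl-1-(3-methylbut-2-enoyloxy)pent-3-en-1-yl]furan-2-yl]magnesium chloride (LiCl complex) | CC(C)=CC[C@H](OC(=O)C=C(C)C)c1coc([Mg]Cl)c1 | intermediate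
12 | (1S)-1-[5-(4-ethenyl-1-hydroxy-3-isopropoxy-4-trimethylsilyloxycyclobut-2-en-1-yl)furan-3-yl]-4-methylpent-3-en-1-yl 3-methylbut-2-enoate (present as its magnesium alkoxide; epimer mixture) | CC(C)=CC[C@H](OC(=O)C=C(C)C)c1coc(C2(O)C=C(OC(C)C)C2(O[Si](C)(C)C)C=C)c1 | intermediate
13 | (1S)-1-[5-(4-ethenyl-4-hydroxy-3-oxocyclobut-1-en-1-yl)furan-3-yl]-4-methylpent-3-en-1-yl 3-methylbut-2-enoate (two carbinol epimers) | CC(C)=CC[C@H](OC(=O)C=C(C)C)c1coc(C2=CC(=O)C2(O)C=C)c1 | intermediate
14 | (1S)-1-[5-[(3Z)-4-hydroxy-1-oxohexa-1,3,5-trien-3-yl]furan-3-yl]-4-methylpent-3-en-1-yl 3-methylbut-2-enoate (dienylketene) | CC(C)=CC[C@H](OC(=O)C=C(C)C)c1coc(/C(C=C=O)=C(\O)C=C)c1 | intermediate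
15 | (1S)-1-[5-(2,5-dihydroxyphenyl)furan-3-yl]-4-methylpent-3-en-1-yl 3-methylbut-2-enoate (hydroquinone) | CC(C)=CC[C@H](OC(=O)C=C(C)C)c1coc(-c2cc(O)ccc2O)c1 | intermediate
16 | (1S)-1-[5-(3,6-dioxocyclohexa-1,4-dien-1-yl)furan-3-yl]-4-methylpent-3-en-1-yl 3-methylbut-2-enoate | CC(C)=CC[C@H](OC(=O)C=C(C)C)c1coc(C2=CC(=O)C=CC2=O)c1 | target

**Total step count:** 8
**Longest linear sequence:** 5 steps (steps 4, 5, 6, 7, 8 from compound 6; the branch from compound 1 through steps 1, 2, 3, 7, 8 is equally long)

**Steps most likely to fail**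

1. Step 7. What may go wrong: the bromine–magnesium exchange is too slow at a temperature the ester tolerates, so i-PrMgCl or the furylmagnesium species attacks the senecioate, or the heteroaryl Grignard adds incompletely to the vinylogous-ester carbonyl. The fallback sets out from compound 8 and comes back at compound 13. Alcohol 8 is treated with n-BuLi (2.1 equiv, THF, −78 °C), the first equivalent forming the alkoxide and the second effecting bromine–lithium exchange, to give lithium (1S)-1-(5-lithiofuran-3-yl)-4-methylpent-3-en-1-olate F1. Addition of 5 at −78 °C should give (1S)-1-[5-(4-ethenyl-1-hydroxy-3-isopropoxy-4-trimethylsilyloxycyclobut-2-en-1-yl)furan-3-yl]-4-methylpent-3-en-1-ol F2 as its dilithium alkoxide. Work-up with 1 M HCl as in step 7 should bring about transposition and desilylation to 4-ethenyl-4-hydroxy-3-[4-[(1S)-1-hydroxy-4-methylpent-3-en-1-yl]furan-2-yl]cyclobut-2-en-1-one F3. Steglich esterification with 9 (DCC, cat. DMAP, CH2Cl2, 0 °C) should then acylate the secondary carbinol in preference to the hindered tertiary one and give 13.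

2. Step 8. What may go wrong: the dienylketene is diverted (trapping by the enol hydroxyl to a butenolide after outward rotation of the vinyl group, or ketene oligomerisation), or the quinone is consumed at 110 °C by cycloaddition with furan units. The fallback sets out from compound 10 and comes back at compound 16; the six-membered ring is then bought as an arene instead of being made. Suzuki–Miyaura coupling of 10 with (2,5-dimethoxyphenyl)boronic acid (Pd(PPh3)4, K3PO4, dioxane/H2O, 80 °C) should give (1S)-1-[5-(2,5-dimethoxyphenyl)furan-3-yl]-4-methylpent-3-en-1-yl 3-methylbut-2-enoate F4. Oxidative demethylation with (NH4)2Ce(NO3)6 in MeCN/H2O at 0 °C should then give 16.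

3. Step 2. What may go wrong: loss of regio- and chemocontrol in the Grignard addition to the small, highly electrophilic dione 3 (attack at the vinylogous-ester carbonyl, double addition), and decomposition of the sensitive carbinol 4 on isolation. The fallback sets out from compounds 1 and 10 (through Grignard 11, made as in step 7) and comes back at compound 13; the semisquarate branch is dropped and the order of introduction is inverted.
   - Addition of 11 to 1 (THF, −78 °C; aq NH4Cl) should give (1S)-1-[5-(1-hydroxy-2,3-diisopropoxy-4-oxocyclobut-2-en-1-yl)furan-3-yl]-4-methylpent-3-en-1-yl 3-methylbut-2-enoate F5.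
   - Luche reduction (NaBH4, CeCl3·7H2O, MeOH, −78 → 0 °C) of the remaining carbonyl should give (1S)-1-[5-(1,4-dihydroxy-2,3-diisopropoxycyclobut-2-en-1-yl)furan-3-yl]-4-methylpent-3-en-1-yl 3-methylbut-2-enoate F6.
   - Catalytic HCl in wet CH2Cl2 should effect the double carbonyl transposition to (1S)-1-[5-(3,4-dioxocyclobut-1-en-1-yl)furan-3-yl]-4-methylpent-3-en-1-yl 3-methylbut-2-enoate F7.
   - CH2=CHMgBr (THF, −78 °C; aq NH4Cl) should add to the carbonyl next to the furyl-bearing carbon, the other carbonyl being deactivated as a vinylogous acylfuran, and give 13. Any carbinol from attack at the other carbonyl would ring-expand in step 8 to the same hydroquinone 15.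

**Further compounds**
F1 | step 7 | lithium (1S)-1-(5-lithiofuran-3-yl)-4-methylpent-3-en-1-olate | CC(C)=CC[C@H](O[Li])c1coc([Li])c1
F2 | step 7 | (1S)-1-[5-(4-ethenyl-1-hydroxy-3-isopropoxy-4-trimethylsilyloxycyclobut-2-en-1-yl)furan-3-yl]-4-methylpent-3-en-1-ol (formed as its dilithium alkoxide) | CC(C)=CC[C@H](O)c1coc(C2(O)C=C(OC(C)C)C2(O[Si](C)(C)C)C=C)c1
F3 | step 7 | 4-ethenyl-4-hydroxy-3-[4-[(1S)-1-hydroxy-4-methylpent-3-en-1-yl]furan-2-yl]cyclobut-2-en-1-one | CC(C)=CC[C@H](O)c1coc(C2=CC(=O)C2(O)C=C)c1
F4 | step 8 | (1S)-1-[5-(2,5-dimethoxyphenyl)furan-3-yl]-4-methylpent-3-en-1-yl 3-methylbut-2-enoate | CC(C)=CC[C@H](OC(=O)C=C(C)C)c1coc(-c2cc(OC)ccc2OC)c1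
F5 | step 2 | (1S)-1-[5-(1-hydroxy-2,3-diisopropoxy-4-oxocyclobut-2-en-1-yl)furan-3-yl]-4-methylpent-3-en-1-yl 3-methylbut-2-enoate | CC(C)=CC[C@H](OC(=O)C=C(C)C)c1coc(C2(O)C(OC(C)C)=C(OC(C)C)C2=O)c1
F6 | step 2 | (1S)-1-[5-(1,4-dihydroxy-2,3-diisopropoxycyclobut-2-en-1-yl)furan-3-yl]-4-methylpent-3-en-1-yl 3-methylbut-2-enoate | CC(C)=CC[C@H](OC(=O)C=C(C)C)c1coc(C2(O)C(OC(C)C)=C(OC(C)C)C2O)c1
F7 | step 2 | (1S)-1-[5-(3,4-dioxocyclobut-1-en-1-yl)furan-3-yl]-4-methylpent-3-en-1-yl 3-methylbut-2-enoate | CC(C)=CC[C@H](OC(=O)C=C(C)C)c1coc(C2=CC(=O)C2=O)c1
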